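**Remarks.** Compounds 1, 3 and 6 are taken as commercial. Flavone numbering (O1, C2, C3, C4, C4a, C5–C8, C8a; ring B primed) is used for the corresponding atoms of every intermediate, also before ring A exists.

## Analysis of the target

Compound 12 is a flavone: a 4H-chromen-4-one (benzo ring A fused to pyranone ring C) with a 3,4,5-trimethoxyphenyl ring B on C2. It has no stereocentre, so the problem is purely one of constitution. Ring A carries no hydrogen: C4a bears the C4 carbonyl, C5, C6 and C7 bear methoxy groups, C8 bears the free hydroxyl and C8a bears O1. Five contiguous ring carbons are therefore oxygenated, and exactly one of those oxygens is unalkylated. The C8 hydroxyl is para to the C5 methoxy group, so ring A is a hydroquinone monomethyl ether that strong oxidants would take to the 5,8-quinone. The C5 ether is peri to the C4 carbonyl and is the one most easily cleaved by Lewis acids. In a 5,8-diol, conversely, the chelated 5-OH is the less nucleophilic hydroxyl, so selective methylation would give the wrong isomer. Ring C is a vinylogous ester that nucleophiles open at C2. The difficulty is thus a hexasubstituted benzene ring in which the C5 and C8 oxygens must be told apart by construction and not by late selective alkylation or dealkylation.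

## Retrosynthetic reasoning

**12 to 9.** Ring A is opened at C8–C8a and its carbons C5–C8 are folded back into a four-membered ring, so that 12 becomes its constitutional isomer 9, a 4-methoxycyclobutenone bearing the intact rings B and C. The cut is placed here because C8 carries the only free hydroxyl. If C8 is the ketene carbon of the ring-opened form 10, its oxygen can only end as a phenol, while the oxygen on C5 is already a methyl ether. The forward reaction must open the cyclobutenone with the methoxy group turning outward, close the ketene onto the pyranone CH next to O1, and enolize the dienone 11. The gain is that the whole of ring A, with its four oxygenated carbons C5–C8 in the right pattern, appears in one operation without a protecting group.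

**9 to 8.** The C5 oxygen–methyl bond is cut. Methylating the tertiary alcohol of 8 before ring A exists distinguishes the C5 oxygen from the C8 oxygen by timing. This needs only a non-basic O-methylation.

**8 to 5 and 6.** The C4a–C5 bond is cut. Carbons C5–C8 with the C6 and C7 methoxy groups come from the symmetric cyclobutenedione 6. C4a comes from the iodopyranone 5, used as its magnesium derivative 7. The forward step is a 1,2-addition to one of two equivalent carbonyl groups, so no regiochemical question arises.

**5 to 2 and 3.** Ring C is cut at C2–C3 and at O1–C8a. The aroyl chloride 3 supplies ring B and C2, and the iodo enone 2 supplies C3, C4, C4a and C8a. The iodine is already on the carbon that becomes C4a, so no site-selective halogenation of a pyranone with two α positions and an electron-rich aryl ring is needed. The forward step is a C-acylation of a ketone enolate, giving 4, followed by acid cyclization with loss of methanol.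

**2 to 1.** The C–I bond is cut, leading back to the commercial β-methoxy enone 1 by α-iodination of a vinylogous ester.

## Alternatives that were turned down

Alternative 1: The textbook disconnection cuts ring C at O1–C2 and C2–C3 and keeps ring A as a purchased benzene. The acetophenone A1 would be O-acylated with 3, rearranged with base (Baker–Venkataraman rearrangement) and cyclodehydrated to the 8-benzyloxyflavone A2, and hydrogenolysis would give 12. It was turned down because none of these steps addresses the hard feature. All of the difficulty moves into A1, a hexasubstituted benzene with five oxygen substituents in three different states. No simple commercial arene supplies that pattern, so A1 would need a series of ring oxidations and selective protections on a polyoxygenated arene, each with its own regiochemical question. The estimate is eight to ten steps, about twice the chosen route.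

Alternative 2: The C8–O bond is cut and made last on the preformed hexamethoxyflavone A3, by electrophilic bromination to A4 followed by metal-catalysed hydroxylation. C8–H is the only C–H of ring A and is activated by O1 and the C7 methoxy group (ortho) and by the C5 methoxy group (para). However, C3–H (the β-carbon of the enol ether in ring C) and C2'/C6'–H of ring B (each ortho and para to methoxy groups) are comparably nucleophilic, so three sites compete. C8 is flanked on both sides, which rules out a sterically governed C–H borylation. Hydroxylation of a doubly ortho-substituted, electron-rich aryl bromide is slow and competes with hydrodehalogenation. The move forms one bond only and leaves the skeleton to the textbook sequence, for about six steps in all.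

Alternative 3: Ring A is cut at C5–C6, C7–C8 and C8–C8a in a Dötz benzannulation. The pentacarbonylchromium carbene complex A5 (zerovalent chromium) would be heated with dimethoxyacetylene A6. Alkyne and one CO ligand insert, and the vinylketene closes onto the pyranone CH to give 12, with the carbene carbon as C5–OMe and the CO carbon as C8–OH. The regiochemical logic is the same as in the chosen route, but the means are worse. A6 is an ynediether that polymerizes and cannot be stored. A5 would have to be made from a metalated pyranone and Cr(CO)6 with the C4 carbonyl unprotected. Chromium is stoichiometric, and electron-rich alkynes divert such complexes to five-membered-ring products. Compound 6 supplies the same two methoxy-bearing carbons in a stable commercial form.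

Key step: step 5

## Route

Step 1
Reactants: 1 (E)-4-methoxybut-3-en-2-one
Product: 2 (Z)-3-iodo-4-methoxybut-3-en-2-one
Conditions: NIS, AcOH, CH2Cl2, rt, dark; then Et3N, 0 °C
Reagents that add atoms: N-iodosuccinimide, O=C1CCC(=O)N1I
Why: Iodoacetoxylation of the enol ether double bond and elimination of AcOH with Et3N should give the α-iodo vinylogous ester, as in the α-iodination of β-methoxyacrylates; the Z isomer (iodine cis to methoxy) is expected, and the geometry is lost in step 2 in any case.

Step 2
Reactants: 2 (Z)-3-iodo-4-methoxybut-3-en-2-one; 3 3,4,5-trimethoxybenzoyl chloride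
Product: 5 5-iodo-2-(3,4,5-trimethoxyphenyl)-4H-pyran-4-one, via acyclic iodo diketone 4 (not isolated)
Conditions: 2 (2 equiv), LiN(SiMe3)2 (2 equiv), THF, −78 °C; 3 (1 equiv), −78 °C; aq. NH4Cl; then CF3CO2H, CH2Cl2, rt
Reagents that add atoms: none
Why: Kinetic deprotonation of the methyl ketone and C-acylation of the lithium dienolate by the aroyl chloride should give 4 (the second equivalent of enolate is used up in deprotonating 4); under acid the enol oxygen adds to the β-methoxy enone carbon and methanol is lost, the enolate acylation and acid cyclization route to 4-pyranones, and the vinyl iodide is inert to the amide base at −78 °C.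

Step 3
Reactants: 5 5-iodo-2-(3,4,5-trimethoxyphenyl)-4H-pyran-4-one; 6 dimethyl squarate (3,4-dimethoxycyclobut-3-ene-1,2-dione)
Product: 8 4-hydroxy-2,3-dimethoxy-4-[4-oxo-6-(3,4,5-trimethoxyphenyl)-4H-pyran-3-yl]cyclobut-2-en-1-one (racemic), via pyranonylmagnesium chloride 7 (not isolated)
Conditions: 5, iPrMgCl·LiCl, THF, −40 °C; then added to 6 (1.2 equiv), THF, −78 to −20 °C; aq. NH4Cl
Reagents that add atoms: none
Why: Iodine–magnesium exchange on an alkenyl iodide α to a carbonyl group is fast at −40 °C and should outrun addition of the reagent to the vinylogous ester; the alkenyl Grignard reagent 7 then adds 1,2 to one of the two equivalent strained carbonyl groups of 6, the standard entry to 4-substituted 4-hydroxycyclobutenones; the new quaternary stereocentre forms as a racemate and is destroyed in step 5.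

Step 4
Reactants: 8 4-hydroxy-2,3-dimethoxy-4-[4-oxo-6-(3,4,5-trimethoxyphenyl)-4H-pyran-3-yl]cyclobut-2-en-1-one
Product: 9 2,3,4-trimethoxy-4-[4-oxo-6-(3,4,5-trimethoxyphenyl)-4H-pyran-3-yl]cyclobut-2-en-1-one (racemic)
Conditions: MeI (excess), Ag2O, MeCN, rt, dark
Reagents that add atoms: iodomethane, CI
Why: Purdie methylation of the tertiary alcohol under non-basic conditions avoids retro-addition or ring opening of a free cyclobutenol alkoxide; it fixes the future C5 oxygen as its methyl ether before ring A exists.

Step 5
Reactants: 9 2,3,4-trimethoxy-4-[4-oxo-6-(3,4,5-trimethoxyphenyl)-4H-pyran-3-yl]cyclobut-2-en-1-one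
Product: 12 8-hydroxy-5,6,7-trimethoxy-2-(3,4,5-trimethoxyphenyl)-4H-chromen-4-one (target), via dienylketene 10 (not isolated), via 8aH-cyclohexadienone 11 (not isolated)
Conditions: p-xylene (0.01 M, degassed), 140 °C, Ar
Reagents that add atoms: none
Why: Heating should open the cyclobutenone by a conrotatory 4π electrocyclic cleavage of the C5–C8 σ bond, in which the donor methoxy group on the sp3 carbon turns outward, so that the pyranonyl group turns inward and the ketene of 10 is formed cis to it. Ring A then closes by a disrotatory 6π electrocyclization in which the ketene carbon (C8) bonds to the pyranone CH next to the ring oxygen (C8a), giving dienone 11. Enolization of 11, which moves the C8a hydrogen to the C8 oxygen, is driven by aromatization and gives 12. The closest known reaction type is the Moore rearrangement of 4-aryl-, 4-heteroaryl- and 4-alkenyl-4-alkoxycyclobutenones to hydroquinone monoethers, which includes closures onto the oxygen-bearing carbon of 3-furyl groups and onto electron-poor pyridine carbons. No stereocentre remains, since the one in 9 is lost on ring opening and the one in 11 on enolization. The selectivity needed is constitutional and is fixed by connectivity: C4a has only one neighbour that carries hydrogen (C8a), its other neighbour being the C4 carbonyl carbon, and the ketene oxygen can only become the free hydroxyl on C8 while the oxygen methylated in step 4 stays on C5. High dilution keeps the ketene from adding to phenol already formed.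

## Compound list

1 | (E)-4-methoxybut-3-en-2-one | CO/C=C/C(C)=O | starting material
2 | (Z)-3-iodo-4-methoxybut-3-en-2-one | CO/C=C(\I)C(C)=O | intermediate
3 | 3,4,5-trimethoxybenzoyl chloride | COc1cc(C(=O)Cl)cc(OC)c1OC | starting material
4 | (Z)-4-iodo-5-methoxy-1-(3,4,5-trimethoxyphenyl)pent-4-ene-1,3-dione (not isolated) | CO/C=C(\I)C(=O)CC(=O)c1cc(OC)c(OC)c(OC)c1 | intermediate
5 | 5-iodo-2-(3,4,5-trimethoxyphenyl)-4H-pyran-4-one | COc1cc(-c2cc(=O)c(I)co2)cc(OC)c1OC | intermediate
6 | dimethyl squarate (3,4-dimethoxycyclobut-3-ene-1,2-dione) | COC1=C(OC)C(=O)C1=O | starting material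
7 | [4-oxo-6-(3,4,5-trimethoxyphenyl)-4H-pyran-3-yl]magnesium chloride, LiCl complex (not isolated) | COc1cc(-c2cc(=O)c([Mg]Cl)co2)cc(OC)c1OC | intermediate
8 | 4-hydroxy-2,3-dimethoxy-4-[4-oxo-6-(3,4,5-trimethoxyphenyl)-4H-pyran-3-yl]cyclobut-2-en-1-one, racemic | COC1=C(OC)C(O)(c2coc(-c3cc(OC)c(OC)c(OC)c3)cc2=O)C1=O | intermediate
9 | 2,3,4-trimethoxy-4-[4-oxo-6-(3,4,5-trimethoxyphenyl)-4H-pyran-3-yl]cyclobut-2-en-1-one, racemic | COC1=C(OC)C(OC)(c2coc(-c3cc(OC)c(OC)c(OC)c3)cc2=O)C1=O | intermediate
10 | (3Z)-2,3,4-trimethoxy-4-[4-oxo-6-(3,4,5-trimethoxyphenyl)-4H-pyran-3-yl]buta-1,3-dien-1-one (not isolated) | O=C=C(OC)/C(OC)=C(/OC)c1coc(-c2cc(OC)c(OC)c(OC)c2)cc1=O | intermediate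
11 | 5,6,7-trimethoxy-2-(3,4,5-trimethoxyphenyl)-8aH-chromene-4,8-dione, racemic (not isolated) | COC1=C(OC)C(=O)C2OC(c3cc(OC)c(OC)c(OC)c3)=CC(=O)C2=C1OC | intermediate
12 | 8-hydroxy-5,6,7-trimethoxy-2-(3,4,5-trimethoxyphenyl)-4H-chromen-4-one | COc1cc(-c2cc(=O)c3c(OC)c(OC)c(OC)c(O)c3o2)cc(OC)c1OC | target

## Step count and risk

Total step count: 5. Longest linear sequence: 5 steps (1, 2, 5, 8, 9, 12); 3 and 6 enter at steps 2 and 3.

**Step 5 (key step).** The ketene of 10 must close onto C8a, a carbon that is β to the C4 carbonyl and part of a weakly aromatic pyranone. If this closure is slow, ring opening stays reversible and the ketene is lost to dimerization or to acylation of phenol already formed. The fallback turns the annulation round so that the ketene closes onto the nucleophilic α-carbon of the pyranone. It sets out from 1 and 3 and comes back to the route at 12.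
- Acylation of the lithium enolate of 1 with 3 should give (E)-5-methoxy-1-(3,4,5-trimethoxyphenyl)pent-4-ene-1,3-dione F1, which CF3CO2H cyclizes to 2-(3,4,5-trimethoxyphenyl)-4H-pyran-4-one F2.
- Deprotonation next to the ring oxygen with TMPMgCl·LiCl (TMP = 2,2,6,6-tetramethylpiperidide) at −40 °C should give [4-oxo-6-(3,4,5-trimethoxyphenyl)-4H-pyran-2-yl]magnesium chloride F3. Addition to 6 gives 4-hydroxy-2,3-dimethoxy-4-[4-oxo-6-(3,4,5-trimethoxyphenyl)-4H-pyran-2-yl]cyclobut-2-en-1-one F4.
- Protection with MOMCl and iPr2NEt gives the methoxymethyl ether 2,3-dimethoxy-4-(methoxymethoxy)-4-[4-oxo-6-(3,4,5-trimethoxyphenyl)-4H-pyran-2-yl]cyclobut-2-en-1-one F5.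
- Thermolysis in p-xylene closes the ketene onto the enol-ether β-carbon (C4a) and should give 5-hydroxy-6,7-dimethoxy-8-(methoxymethoxy)-2-(3,4,5-trimethoxyphenyl)-4H-chromen-4-one F6.
- Methylation of the chelated 5-OH (Me2SO4, K2CO3, acetone, reflux) gives 5,6,7-trimethoxy-8-(methoxymethoxy)-2-(3,4,5-trimethoxyphenyl)-4H-chromen-4-one F7, and HCl in MeOH removes the acetal to give 12.

**Step 3.** The magnesiated pyranone 7 may be lost before it adds. The metal and O1 lie trans across the double bond, so β-elimination with ring opening is possible, and the exchange reagent may add to the pyranone. The fallback is a Nozaki–Hiyama–Kishi coupling, which sets out from 5 and 6 and comes back at 8. With CrCl2 (excess) and NiCl2 (catalytic) in DMF at rt, oxidative addition of the C–I bond to zerovalent nickel and transmetalation should give dichloro[4-oxo-6-(3,4,5-trimethoxyphenyl)-4H-pyran-3-yl]chromium F8 (trivalent chromium). This species is non-basic and carbonyl-tolerant, and it should add to the strained carbonyl of 6.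

**Step 2.** The lithium dienolate of 2 may self-condense or decompose before acylation, or acylation may occur on oxygen. The fallback makes the same iodopyranone by cycloaddition and late dehydrogenation. It sets out from 3 and comes back at 5.
- Reduction of 3 with LiAlH(OtBu)3 (THF, −78 °C) gives 3,4,5-trimethoxybenzaldehyde F9, which is also commercial.
- Hetero-Diels–Alder reaction with (E)-1-methoxy-3-(trimethylsilyloxy)buta-1,3-diene, mediated by ZnCl2, gives 2-methoxy-6-(3,4,5-trimethoxyphenyl)-4-(trimethylsilyloxy)-5,6-dihydro-2H-pyran F10. CF3CO2H converts it to racemic 2-(3,4,5-trimethoxyphenyl)-2,3-dihydro-4H-pyran-4-one F11.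
- α-Iodination with I2 and pyridine, at the only vinylic α position, gives 5-iodo-2-(3,4,5-trimethoxyphenyl)-2,3-dihydro-4H-pyran-4-one F12.
- Dehydrogenation with DDQ in dioxane (hydride abstraction from the benzylic C2 next to oxygen, as with flavanones) gives 5.

## Further compounds

F1 | step 5 | (E)-5-methoxy-1-(3,4,5-trimethoxyphenyl)pent-4-ene-1,3-dione | CO/C=C/C(=O)CC(=O)c1cc(OC)c(OC)c(OC)c1
F2 | step 5 | 2-(3,4,5-trimethoxyphenyl)-4H-pyran-4-one | COc1cc(-c2cc(=O)cco2)cc(OC)c1OC
F3 | step 5 | [4-oxo-6-(3,4,5-trimethoxyphenyl)-4H-pyran-2-yl]magnesium chloride | COc1cc(-c2cc(=O)cc([Mg]Cl)o2)cc(OC)c1OC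
F4 | step 5 | 4-hydroxy-2,3-dimethoxy-4-[4-oxo-6-(3,4,5-trimethoxyphenyl)-4H-pyran-2-yl]cyclobut-2-en-1-one, racemic | COC1=C(OC)C(O)(c2cc(=O)cc(-c3cc(OC)c(OC)c(OC)c3)o2)C1=O
F5 | step 5 | 2,3-dimethoxy-4-(methoxymethoxy)-4-[4-oxo-6-(3,4,5-trimethoxyphenyl)-4H-pyran-2-yl]cyclobut-2-en-1-one, racemic | COCOC1(c2cc(=O)cc(-c3cc(OC)c(OC)c(OC)c3)o2)C(OC)=C(OC)C1=O
F6 | step 5 | 5-hydroxy-6,7-dimethoxy-8-(methoxymethoxy)-2-(3,4,5-trimethoxyphenyl)-4H-chromen-4-one | COCOc1c(OC)c(OC)c(O)c2c(=O)cc(-c3cc(OC)c(OC)c(OC)c3)oc12
F7 | step 5 | 5,6,7-trimethoxy-8-(methoxymethoxy)-2-(3,4,5-trimethoxyphenyl)-4H-chromen-4-one | COCOc1c(OC)c(OC)c(OC)c2c(=O)cc(-c3cc(OC)c(OC)c(OC)c3)oc12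
F8 | step 3 | dichloro[4-oxo-6-(3,4,5-trimethoxyphenyl)-4H-pyran-3-yl]chromium | COc1cc(-c2cc(=O)c([Cr](Cl)Cl)co2)cc(OC)c1OC
F9 | step 2 | 3,4,5-trimethoxybenzaldehyde | COc1cc(C=O)cc(OC)c1OC
F10 | step 2 | 2-methoxy-6-(3,4,5-trimethoxyphenyl)-4-(trimethylsilyloxy)-5,6-dihydro-2H-pyran, racemic mixture of diastereomers | COC1C=C(O[Si](C)(C)C)CC(c2cc(OC)c(OC)c(OC)c2)O1
F11 | step 2 | 2-(3,4,5-trimethoxyphenyl)-2,3-dihydro-4H-pyran-4-one, racemic | COc1cc(C2CC(=O)C=CO2)cc(OC)c1OC
F12 | step 2 | 5-iodo-2-(3,4,5-trimethoxyphenyl)-2,3-dihydro-4H-pyran-4-one, racemic | COc1cc(C2CC(=O)C(I)=CO2)cc(OC)c1OC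
A1 | alternative 1 | 1-[3-(benzyloxy)-2-hydroxy-4,5,6-trimethoxyphenyl]ethan-1-one | CC(=O)c1c(O)c(OCc2ccccc2)c(OC)c(OC)c1OC
A2 | alternative 1 | 8-(benzyloxy)-5,6,7-trimethoxy-2-(3,4,5-trimethoxyphenyl)-4H-chromen-4-one | COc1cc(-c2cc(=O)c3c(OC)c(OC)c(OC)c(OCc4ccccc4)c3o2)cc(OC)c1OC
A3 | alternative 2 | 5,6,7-trimethoxy-2-(3,4,5-trimethoxyphenyl)-4H-chromen-4-one | COc1cc(-c2cc(=O)c3c(OC)c(OC)c(OC)cc3o2)cc(OC)c1OC
A4 | alternative 2 | 8-bromo-5,6,7-trimethoxy-2-(3,4,5-trimethoxyphenyl)-4H-chromen-4-one | COc1cc(-c2cc(=O)c3c(OC)c(OC)c(OC)c(Br)c3o2)cc(OC)c1OC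
A5 | alternative 3 | pentacarbonyl{methoxy[4-oxo-6-(3,4,5-trimethoxyphenyl)-4H-pyran-3-yl]methylidene}chromium | COC(c1coc(-c2cc(OC)c(OC)c(OC)c2)cc1=O)=[Cr](=C=O)(=C=O)(=C=O)(=C=O)=C=O
A6 | alternative 3 | dimethoxyacetylene | COC#COC
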